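**Plan**

Numbering: undeca-4,8-diene chain with C1 = CH(OAc) on the lactone, C6 = allylic CH(OAc), C7 = CH2, C11 = CH2 on the furan; C2' = methyl-bearing lactone carbon.
Retrosynthesis: the C6 acetate is removed, then the C6–C7 bond is cut. The enabling feature is the homoallylic array O–C6H–C7H2–C8(CH3)=C9H, the retron of an allylboration with allyl shift; the γ-lactone ring and the furan ring are spectators.
This gives an enal (C1–C6 with lactone and C1 acetate) and a 2-methylallyl boronate (C7–C11 with furan, boron on C9). The enal goes back to geranyl acetate through the lactone C–O bond (epoxy ester cyclisation), the C3'–C4' bond (Johnson–Claisen) and the C1–C2' bond (isopropenyl addition).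
The boronate is cut at C8–C9 (lithiation–borylation with isopropenyl-Bpin) and at the furan–C11 bond (3-furyllithium and oxetane).
Forward: the C1–C6 chain is built, the lactone ring closes in step 4, the bought furan ring never meets ozone, dioxirane or acid, the halves are joined in step 11, and the last acetate is added.
Stereochemistry: C1 and C2' come from a Shi epoxidation followed by invertive lactonisation; C6 and the 8E alkene come from chirality transfer from the (−)-sparteine-derived C–B centre; 4E comes from geranyl acetate.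

Key step: step 11

Remark: the secondary allylic alcohol made in step 2 is used as the racemate because its stereocentre is destroyed in step 3; metal alkoxides present before aqueous quench are counted as salt forms of the product alcohol.

**Route**

Step 1
Reactants: 1 geranyl acetate
Product: 3 (2E)-3-methyl-6-oxohex-2-en-1-yl acetate, via ozonide 2 (not isolated)
Conditions: O3 (1.0 equiv, Sudan Red 7B end point), CH2Cl2, −78 °C; then Me2S, −78 °C to rt
Reagents that add atoms: ozone, [O-][O+]=O
Why: Chemoselective ozonolysis should cleave the electron-rich 6,7-alkene much faster than the 2,3-alkene deactivated by the allylic acetoxy group, and Me2S reduces ozonide 2 to the aldehyde; no stereocentre is formed.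

Step 2
Reactants: 3 (2E)-3-methyl-6-oxohex-2-en-1-yl acetate; 4 isopropenylmagnesium bromide
Product: 5 (2E)-6-hydroxy-3,7-dimethylocta-2,7-dien-1-yl acetate (racemic)
Conditions: 4 (1.1 equiv), THF, −78 °C; then pH 7 buffer
Reagents that add atoms: none
Why: Grignard 1,2-addition should be much faster at the aldehyde than at the acetate at −78 °C; the new carbinol centre is formed as the racemate and is destroyed in step 3.

Step 3
Reactants: 5 (2E)-6-hydroxy-3,7-dimethylocta-2,7-dien-1-yl acetate; 6 triethyl orthoacetate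
Product: 8 ethyl (4E,8E)-10-(acetyloxy)-4,8-dimethyldeca-4,8-dienoate, via ketene acetal 7 (not isolated)
Conditions: 6 (7 equiv), EtCO2H (0.1 equiv), 140 °C, EtOH distilled off
Reagents that add atoms: none
Why: Johnson–Claisen rearrangement through a chair transition state with the chain pseudo-equatorial (an axial chain would clash with the ethoxy group) should give the (4E)-trisubstituted alkene and removes the carbinol stereocentre.

Step 4
Reactants: 8 ethyl (4E,8E)-10-(acetyloxy)-4,8-dimethyldeca-4,8-dienoate
Product: 10 (2E,6R)-6-hydroxy-3-methyl-6-[(2S)-2-methyl-5-oxooxolan-2-yl]hex-2-en-1-yl acetate, via epoxy ester 9 (not isolated)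
Conditions: 1,2:4,5-di-O-isopropylidene-β-D-erythro-2,3-hexodiulo-2,6-pyranose (0.3 equiv), Oxone (2KHSO5·KHSO4·K2SO4), K2CO3, Bu4NHSO4 (cat.), MeCN/CH2(OMe)2, aq. Na2B4O7/Na2EDTA buffer, 0 °C; extractive work-up; then p-TsOH·H2O (0.2 equiv), wet CH2Cl2, rt
Reagents that add atoms: potassium peroxymonosulfate, [K+].[O-]S(=O)(=O)OO; water, O
Why: Shi asymmetric epoxidation (spiro transition state of the D-fructose-derived dioxirane) should oxidise only the isolated 4,5-alkene, the 8,9-alkene being deactivated by its allylic acetate, and set both epoxide carbons as (R); acid then drives 5-exo attack of the ester carbonyl oxygen on the tertiary epoxide carbon with inversion, so the lactone carbon becomes (S) and the carbinol stays (R).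

Step 5
Reactants: 10 (2E,6R)-6-hydroxy-3-methyl-6-[(2S)-2-methyl-5-oxooxolan-2-yl]hex-2-en-1-yl acetate
Product: 11 (2E,6R)-3-methyl-6-[(2S)-2-methyl-5-oxooxolan-2-yl]hex-2-ene-1,6-diyl diacetate
Conditions: Ac2O (2 equiv), pyridine, DMAP (0.1 equiv), CH2Cl2, 0 °C to rt
Reagents that add atoms: acetic anhydride, CC(=O)OC(C)=O
Why: DMAP-catalysed O-acetylation should acylate the hindered secondary hydroxyl with retention, installing the C1 acetate of the target before the aldehyde is unveiled.

Step 6
Reactants: 11 (2E,6R)-3-methyl-6-[(2S)-2-methyl-5-oxooxolan-2-yl]hex-2-ene-1,6-diyl diacetate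
Product: 12 (1R,4E)-6-hydroxy-4-methyl-1-[(2S)-2-methyl-5-oxooxolan-2-yl]hex-4-en-1-yl acetate
Conditions: Candida antarctica lipase B (immobilised), pH 7 phosphate buffer/acetone, 30 °C
Reagents that add atoms: none
Why: Enzymatic chemoselective ester hydrolysis should accept the unhindered primary allylic acetate and reject the secondary acetate next to the quaternary lactone carbon, while neutral pH spares the lactone.

Step 7
Reactants: 12 (1R,4E)-6-hydroxy-4-methyl-1-[(2S)-2-methyl-5-oxooxolan-2-yl]hex-4-en-1-yl acetate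
Product: 13 (1R,4E)-4-methyl-1-[(2S)-2-methyl-5-oxooxolan-2-yl]-6-oxohex-4-en-1-yl acetate
Conditions: MnO2 (activated, 15 equiv), CH2Cl2, rt
Reagents that add atoms: none
Why: Allylic oxidation with MnO2 should give the (E)-enal under neutral conditions without touching acetate, lactone or alkene geometry.

Step 8
Reactants: 14 3-bromofuran; 15 oxetane
Product: 17 3-(furan-3-yl)propan-1-ol, via 3-furyllithium 16 (not isolated)
Conditions: n-BuLi (1.05 equiv), THF, −78 °C; then 15 (1.2 equiv), BF3·OEt2 (1.2 equiv), −78 °C; then H2O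
Reagents that add atoms: none
Why: Bromine–lithium exchange gives 3-furyllithium, which is stable at −78 °C, and BF3-activated SN2 ring opening of oxetane should deliver the three-carbon alcohol in one operation.

Step 9
Reactants: 17 3-(furan-3-yl)propan-1-ol
Product: 18 3-(furan-3-yl)propyl N,N-diisopropylcarbamate
Conditions: iPr2NCOCl (1.2 equiv), Et3N (1.5 equiv), CH2Cl2, reflux
Reagents that add atoms: N,N-diisopropylcarbamoyl chloride, CC(C)N(C(C)C)C(Cl)=O
Why: O-carbamoylation installs the directing and leaving group needed for the asymmetric deprotonation of step 10.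

Step 10
Reactants: 18 3-(furan-3-yl)propyl N,N-diisopropylcarbamate; 19 isopropenylboronic acid pinacol ester
Product: 22 2-[(3R)-5-(furan-3-yl)-2-methylpent-1-en-3-yl]-4,4,5,5-tetramethyl-1,3,2-dioxaborolane, via lithiated carbamate 20 (not isolated), via boronate complex 21 (not isolated)
Conditions: s-BuLi (1.3 equiv), (−)-sparteine (1.3 equiv), Et2O, −78 °C; 19 (1.5 equiv), −78 °C; MgBr2·OEt2, then reflux
Reagents that add atoms: none
Why: Lithiation–borylation: carbamate-directed deprotonation with s-BuLi/(−)-sparteine removes the pro-S hydrogen to give the configurationally stable (S)-organolithium 20, borylation proceeds with retention, and the 1,2-metallate shift of the isopropenyl group anti to the leaving carbamate (inversion at carbon) should set the (R)-C–B stereocentre.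

Step 11
Reactants: 22 2-[(3R)-5-(furan-3-yl)-2-methylpent-1-en-3-yl]-4,4,5,5-tetramethyl-1,3,2-dioxaborolane; 13 (1R,4E)-4-methyl-1-[(2S)-2-methyl-5-oxooxolan-2-yl]-6-oxohex-4-en-1-yl acetate
Product: 26 (1R,4E,6S,8E)-11-(furan-3-yl)-6-hydroxy-4,8-dimethyl-1-[(2S)-2-methyl-5-oxooxolan-2-yl]undeca-4,8-dien-1-yl acetate, via butyl boronate complex 23 (not isolated), via allyl borinic ester 24 (not isolated), via product borinate 25 (not isolated)
Conditions: 22 (1.3 equiv), n-BuLi (1.3 equiv), THF, −78 °C; TFAA (1.3 equiv), −78 °C; 13 (1.0 equiv), −78 °C; aq. NaHCO3 at −78 °C, then rt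
Reagents that add atoms: none
Why: n-BuLi adds to boron to give ate complex 23, TFAA acylates one pinacol oxygen to open the ring and leave the more Lewis-acidic allyl borinic ester 24, which binds the aldehyde oxygen of 13 and transfers the allyl group through a closed six-membered chair transition state with allyl shift (SE2'), so the terminal CH2 of the methallyl unit becomes C7 bonded to C6 and the double bond moves to C8=C9; hydrolysis of borinate 25 releases 26. The closest known reaction type is the allylboration of aldehydes with enantioenriched α-substituted β-methallyl pinacol boronic esters after conversion in the flask into borinic esters. No ring is closed. The new stereocentre C6 is controlled by the boron-bearing stereocentre of 22 (1,3-chirality transfer): with the CH2CH2-furyl group and the alkenyl residue of the aldehyde both pseudo-equatorial in the chair, the (R)-boronate should deliver (6S) and the (8E)-alkene together. The step needs E over Z selectivity, which the slim borinic ester should secure (the pinacol ester itself would push the substituent axial and give Z), and it needs reaction at the aldehyde only, which the neutral allylboron reagent at −78 °C secures against lactone and acetate, while the furan is spared because TFAA is not used in excess and the mixture is quenched cold; 1,2-addition follows from the closed transition state. The centres C1 and C2' of 13 are remote from C6 and should not bias the addition, so the reagent decides.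

Step 12
Reactants: 26 (1R,4E,6S,8E)-11-(furan-3-yl)-6-hydroxy-4,8-dimethyl-1-[(2S)-2-methyl-5-oxooxolan-2-yl]undeca-4,8-dien-1-yl acetate
Product: 27 irciformonin F
Conditions: Ac2O (3 equiv), pyridine, DMAP (0.1 equiv), CH2Cl2, 0 °C to rt
Reagents that add atoms: acetic anhydride, CC(=O)OC(C)=O
Why: DMAP-catalysed O-acetylation of the allylic alcohol with retention at C6 should give the target; the basic, non-oxidising conditions spare the furan, the lactone and both alkenes.

**Compound list**

1 | geranyl acetate, (2E)-3,7-dimethylocta-2,6-dien-1-yl acetate | CC(C)=CCC/C(C)=C/COC(C)=O | starting material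
2 | ozonide, 3-[(3E)-5-(acetyloxy)-3-methylpent-3-en-1-yl]-5,5-dimethyl-1,2,4-trioxolane (racemic) | CC(=O)OC/C=C(\C)CCC1OOC(C)(C)O1 | intermediate
3 | (2E)-3-methyl-6-oxohex-2-en-1-yl acetate | CC(=O)OC/C=C(\C)CCC=O | intermediate
4 | isopropenylmagnesium bromide | CC(=C)[Mg]Br | starting material
5 | (2E)-6-hydroxy-3,7-dimethylocta-2,7-dien-1-yl acetate (racemic) | CC(=O)OC/C=C(\C)CCC(O)C(C)=C | intermediate
6 | triethyl orthoacetate | CCOC(C)(OCC)OCC | starting material
7 | ketene acetal, (2E)-6-[(1-ethoxyethenyl)oxy]-3,7-dimethylocta-2,7-dien-1-yl acetate (racemic) | CC(=O)OC/C=C(\C)CCC(OC(=C)OCC)C(C)=C | intermediate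
8 | ethyl (4E,8E)-10-(acetyloxy)-4,8-dimethyldeca-4,8-dienoate | CCOC(=O)CC/C(C)=C/CC/C(C)=C/COC(C)=O | intermediate
9 | epoxy ester, ethyl 3-[(2R,3R)-3-[(3E)-5-(acetyloxy)-3-methylpent-3-en-1-yl]-2-methyloxiran-2-yl]propanoate | CCOC(=O)CC[C@@]1(C)O[C@@H]1CC/C(C)=C/COC(C)=O | intermediate
10 | (2E,6R)-6-hydroxy-3-methyl-6-[(2S)-2-methyl-5-oxooxolan-2-yl]hex-2-en-1-yl acetate | CC(=O)OC/C=C(\C)CC[C@@H](O)[C@]1(C)CCC(=O)O1 | intermediate
11 | (2E,6R)-3-methyl-6-[(2S)-2-methyl-5-oxooxolan-2-yl]hex-2-ene-1,6-diyl diacetate | CC(=O)OC/C=C(\C)CC[C@@H](OC(C)=O)[C@]1(C)CCC(=O)O1 | intermediate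
12 | (1R,4E)-6-hydroxy-4-methyl-1-[(2S)-2-methyl-5-oxooxolan-2-yl]hex-4-en-1-yl acetate | OC/C=C(\C)CC[C@@H](OC(C)=O)[C@]1(C)CCC(=O)O1 | intermediate
13 | (1R,4E)-4-methyl-1-[(2S)-2-methyl-5-oxooxolan-2-yl]-6-oxohex-4-en-1-yl acetate | O=C/C=C(\C)CC[C@@H](OC(C)=O)[C@]1(C)CCC(=O)O1 | intermediate
14 | 3-bromofuran | Brc1ccoc1 | starting material
15 | oxetane | C1COC1 | starting material
16 | 3-furyllithium | [Li]c1ccoc1 | intermediate
17 | 3-(furan-3-yl)propan-1-ol | OCCCc1ccoc1 | intermediate
18 | 3-(furan-3-yl)propyl N,N-diisopropylcarbamate | CC(C)N(C(C)C)C(=O)OCCCc1ccoc1 | intermediate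
19 | isopropenylboronic acid pinacol ester, 4,4,5,5-tetramethyl-2-(prop-1-en-2-yl)-1,3,2-dioxaborolane | CC(=C)B1OC(C)(C)C(C)(C)O1 | starting material
20 | lithiated carbamate, (1S)-3-(furan-3-yl)-1-lithiopropyl N,N-diisopropylcarbamate | [Li][C@@H](CCc1ccoc1)OC(=O)N(C(C)C)C(C)C | intermediate
21 | boronate complex, lithium [(1S)-1-[(diisopropylcarbamoyl)oxy]-3-(furan-3-yl)propyl](isopropenyl)(pinacolato)borate | [Li+].CC(=C)[B-]1(OC(C)(C)C(C)(C)O1)[C@@H](CCc1ccoc1)OC(=O)N(C(C)C)C(C)C | intermediate
22 | 2-[(3R)-5-(furan-3-yl)-2-methylpent-1-en-3-yl]-4,4,5,5-tetramethyl-1,3,2-dioxaborolane | CC(=C)[C@@H](CCc1ccoc1)B1OC(C)(C)C(C)(C)O1 | intermediate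
23 | butyl boronate complex, lithium butyl[(3R)-5-(furan-3-yl)-2-methylpent-1-en-3-yl](pinacolato)borate | [Li+].CCCC[B-]1(OC(C)(C)C(C)(C)O1)[C@H](CCc1ccoc1)C(C)=C | intermediate
24 | allyl borinic ester, 3-({butyl[(3R)-5-(furan-3-yl)-2-methylpent-1-en-3-yl]boranyl}oxy)-2,3-dimethylbutan-2-yl trifluoroacetate | CCCCB(OC(C)(C)C(C)(C)OC(=O)C(F)(F)F)[C@H](CCc1ccoc1)C(C)=C | intermediate
25 | product borinate, the C6 O-boron ester of 26 with the butyl(3-trifluoroacetoxy-2,3-dimethylbutan-2-yloxy)boranyl group | CCCCB(OC(C)(C)C(C)(C)OC(=O)C(F)(F)F)O[C@H](/C=C(\C)CC[C@@H](OC(C)=O)[C@]1(C)CCC(=O)O1)C/C(C)=C/CCc1ccoc1 | intermediate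
26 | (1R,4E,6S,8E)-11-(furan-3-yl)-6-hydroxy-4,8-dimethyl-1-[(2S)-2-methyl-5-oxooxolan-2-yl]undeca-4,8-dien-1-yl acetate | O[C@H](/C=C(\C)CC[C@@H](OC(C)=O)[C@]1(C)CCC(=O)O1)C/C(C)=C/CCc1ccoc1 | intermediate
27 | irciformonin F, (1R,4E,6S,8E)-11-(furan-3-yl)-4,8-dimethyl-1-[(2S)-2-methyl-5-oxooxolan-2-yl]undeca-4,8-diene-1,6-diyl diacetate | CC(=O)O[C@H](/C=C(\C)CC[C@@H](OC(C)=O)[C@]1(C)CCC(=O)O1)C/C(C)=C/CCc1ccoc1 | target

**Step count and risks**

Total steps: 12. Longest linear sequence: 9 steps (steps 1 to 7, then 11 and 12); the boronate branch has 3 steps (8 to 10).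

Most likely to fail, step 11: the E/Z control may erode if the CH2CH2-furyl group takes the pseudo-axial position in the chair, chirality transfer may be incomplete, or the borinic ester may undergo a 1,3-boron shift before it adds. The fallback fixes the alkene geometry before the coupling and sets C6 afterwards by reagent control; it sets out from 17 and 13 and comes back at 26. Swern oxidation of 17 should give 3-(furan-3-yl)propanal F1, and Wittig olefination with Ph3P=C(CH3)CO2Et should give ethyl (2E)-5-(furan-3-yl)-2-methylpent-2-enoate F2. Reduction with i-Bu2AlH should give (2E)-5-(furan-3-yl)-2-methylpent-2-en-1-ol F3, and PPh3/CCl4 should give 3-[(3E)-5-chloro-4-methylpent-3-en-1-yl]furan F4. Zerovalent barium (from BaI2 and lithium biphenylide, THF, −78 °C) should convert F4 into the allylbarium chloride F5, which adds to enal 13 at its unsubstituted allyl terminus with retention of the (E)-geometry to give the C6 epimer mixture F6. Dess–Martin oxidation should give the enone F7, and Corey–Bakshi–Shibata reduction with the (R)-methyl oxazaborolidine and catecholborane at −78 °C (alkenyl as the large group) should give 26.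

Second, step 10: s-BuLi may lithiate the furan 2-position in competition with the carbamate, and the 1,2-shift of the vinyl boronate complex may be slow enough for the complex to revert. The fallback avoids an organolithium base in the presence of the carbamate; it sets out from 16 (made from 14 as in step 8) and comes back at 22. Opening of ethylene oxide by 16 should give 2-(furan-3-yl)ethan-1-ol F8, and CBr4/PPh3 should give 3-(2-bromoethyl)furan F9. Alkylation of lithiated bis(pinacolato)borylmethane (from CH2(Bpin)2 and LiTMP, THF, 0 °C) with F9 should give the geminal bis(boronate) 2,2'-[3-(furan-3-yl)propane-1,1-diyl]bis(4,4,5,5-tetramethyl-1,3,2-dioxaborolane) F10. An enantiotopic-group-selective Suzuki–Miyaura coupling of F10 with 2-bromopropene (Pd(OAc)2, chiral TADDOL-derived phosphoramidite, KOH, dioxane/H2O), with the ligand antipode chosen for the (R)-product, should give 22.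

Third, step 6: the enzyme may not discriminate cleanly between the two acetates, or the lactone may open by hydrolysis. The fallback changes the order of protecting-group events; it sets out from 10 and comes back at 13. Methanolysis of 10 with K2CO3/MeOH, followed by brief acid treatment to re-close any opened lactone, should give (5S)-5-[(1R,4E)-1,6-dihydroxy-4-methylhex-4-en-1-yl]-5-methyloxolan-2-one F11. MnO2 should oxidise only the allylic alcohol to (2E,6R)-6-hydroxy-3-methyl-6-[(2S)-2-methyl-5-oxooxolan-2-yl]hex-2-enal F12, and Ac2O/pyridine/DMAP at 0 °C should then acetylate the secondary hydroxyl to give 13.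

Further compounds

F1 | step 11 | 3-(furan-3-yl)propanal | O=CCCc1ccoc1
F2 | step 11 | ethyl (2E)-5-(furan-3-yl)-2-methylpent-2-enoate | CCOC(=O)/C(C)=C/CCc1ccoc1
F3 | step 11 | (2E)-5-(furan-3-yl)-2-methylpent-2-en-1-ol | OC/C(C)=C/CCc1ccoc1
F4 | step 11 | 3-[(3E)-5-chloro-4-methylpent-3-en-1-yl]furan | ClC/C(C)=C/CCc1ccoc1
F5 | step 11 | [(2E)-5-(furan-3-yl)-2-methylpent-2-en-1-yl]barium chloride | Cl[Ba]C/C(C)=C/CCc1ccoc1
F6 | step 11 | (1R,4E,6RS,8E)-11-(furan-3-yl)-6-hydroxy-4,8-dimethyl-1-[(2S)-2-methyl-5-oxooxolan-2-yl]undeca-4,8-dien-1-yl acetate (C6 epimer mixture) | OC(/C=C(\C)CC[C@@H](OC(C)=O)[C@]1(C)CCC(=O)O1)C/C(C)=C/CCc1ccoc1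
F7 | step 11 | (1R,4E,8E)-11-(furan-3-yl)-4,8-dimethyl-1-[(2S)-2-methyl-5-oxooxolan-2-yl]-6-oxoundeca-4,8-dien-1-yl acetate | O=C(/C=C(\C)CC[C@@H](OC(C)=O)[C@]1(C)CCC(=O)O1)C/C(C)=C/CCc1ccoc1
F8 | step 10 | 2-(furan-3-yl)ethan-1-ol | OCCc1ccoc1
F9 | step 10 | 3-(2-bromoethyl)furan | BrCCc1ccoc1
F10 | step 10 | 2,2'-[3-(furan-3-yl)propane-1,1-diyl]bis(4,4,5,5-tetramethyl-1,3,2-dioxaborolane) | CC1(C)OB(OC1(C)C)C(CCc1ccoc1)B1OC(C)(C)C(C)(C)O1
F11 | step 6 | (5S)-5-[(1R,4E)-1,6-dihydroxy-4-methylhex-4-en-1-yl]-5-methyloxolan-2-one | OC/C=C(\C)CC[C@@H](O)[C@]1(C)CCC(=O)O1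
F12 | step 6 | (2E,6R)-6-hydroxy-3-methyl-6-[(2S)-2-methyl-5-oxooxolan-2-yl]hex-2-enal | O=C/C=C(\C)CC[C@@H](O)[C@]1(C)CCC(=O)O1
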